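## Structural features

The target is a germacranolide: a ten-membered carbocycle (C1 to C10, germacrane numbering, used throughout) fused across C6–C7 to an α-methylene-γ-butyrolactone (lactone oxygen on C6, C11 on C7, carbonyl C12, exocyclic methylene C13). The ring carries two trisubstituted alkenes that are both cis within the ring, C4=C5 with the methyl C15 and C1=C10 with the oxygenated branch C14, so it is a cis,cis-cyclodeca-1,5-diene with the transannular reactivity that goes with that. Four contiguous stereocentres sit on C6 (R), C7 (R), C8 (S) and C9 (R): H6 and H7 are trans on the lactone, C11 and O8 are anti along the extended C6–C9 chain, and O8 and O9 are anti along C7–C10; a fifth centre (R) lies in the 2-methylbutanoate on O14. Three oxygens must end up differentiated beside the lactone: O8 free, O9 acetylated, O14 acylated. Fragile points are the conjugated exo-methylene (Michael acceptor), the acetate next to a free hydroxyl (acyl shift, relactonisation onto O8 under base), the enolisable α-centre of the side-chain ester and the allylic C–O bonds at C6, C9 and C14. The real difficulty is the medium ring with a cis trisubstituted alkene whose branch is oxidised, directly beside two oxygenated stereocentres. The key step uses exactly this corner: C9 is a carbinol bonded to C10, so C1–C10 can be carried as a ring alkyne, the C9–C10 bond can close the ring by alkynyl addition to a C9 aldehyde, and C14 can enter afterwards by a syn addition that within a ring can only give the cis alkene.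

## Logic of the disconnections

34 to 30 and 31. The bonds cut are O8–Si, O9–acetyl and O14–acyl (34 from 33, 33 from 32, 32 from 30 and 31). The three esters and the free hydroxyl are the most base-sensitive part, so they are made last. The gain is that every earlier intermediate carries only silyl ethers. The demand is a clean preference of the primary O14 over the secondary O9 in the first acylation and a final desilylation that never produces an alkoxide next to the acetate.

30 to 24. The bond cut is C11=C13 (30 from 29, 29 from 25, 25 from 24). The exo-methylene is a Michael acceptor that would not survive tin hydride or palladium, so it is placed after all metal chemistry. The gain is a plain saturated lactone in all earlier compounds. The demand is a lactone enolate in a molecule with two allylic oxygens, which is why both are silylated for this one operation with a group that leaves again beside the C8 silyl ether.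

24 to 21. The bond cut is C10–C14, together with the H on C1 (24 from 23, 23 from 22, 22 from 21). Taking the trisubstituted alkene back to a ring alkyne removes both the geometry problem and the branch. The demand is regiochemical: the metal must go to C10, the carbon next to the carbinol, and the addition must be syn.

21 to 19. The bond cut is C9–C10, which opens the ten-membered ring. The gain is an open-chain compound in which only three stereocentres remain and in which the two ends are an aldehyde and a haloalkyne. The demand is threefold: ring closure must beat oligomerisation, the lactone must be ignored, and the aldehyde must be attacked on the face that gives the 8,9-anti carbinol.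

19 to 14. No skeletal bond is cut; the aldehyde is traced to a primary silyl ether, the C8 silyl ether and the primary ether to a diol, the diol to an acetonide and the iodoalkyne to a silylalkyne (19 from 18, 18 from 16, 16 from 15, 15 from 14). The iodoalkyne is installed while the diol is still masked, and the epimerisable α-silyloxy aldehyde is unveiled in one operation and used at once. The demand is that the lactone on O6 does not shift to O8 or O9 while the diol is free.

14 to 6 and 11. The bonds cut are C5–C6 and O–C12. This is the convergent point: 6 brings C1 to C5, C10 and C15 with the C4=C5 geometry already fixed, and 11 brings C6 to C9, C11 and C12 with C7 and C8 set. The demand is addition to the aldehyde in preference to the ester and attack on the face that leads to the 6,7-trans lactone.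

11 to 7. The bonds cut are C6–C7 and C7=C11 (11 from 9, 9 from 8, 8 from 7). C8 comes from the chiral pool; C6 is introduced as a one-carbon nitronate that is later unmasked to the aldehyde. The demand is syn selectivity of the conjugate addition relative to O8.

6 to 1 and 2. The bond cut is C3–C4 (and C5–I). Syn addition of an alkylcopper across 2 fixes the alkene geometry without any separation of isomers. The demand is an alkyne in 1 that stays inert, hence the silyl cap.

## Other disconnections considered

Alternative 1: The cut is C3–C4, C5–C6 and O–C12 at once. The forward step is a one-flask sequence in which the copper reagent from but-3-enylmagnesium bromide A2 adds across 2, the resulting Z-alkenylcopper species is captured by 11, and the alkoxide lactonises to the dienyl lactone A1. In its favour: it merges steps 1 and 5 of the chosen route, avoids the isolated iodide and tBuLi, and a copper nucleophile is less basic towards the enolisable aldehyde. On these counts it is the better tactic for the lactone half. Against it: alkenylcopper and mixed cuprate reagents add to aldehydes sluggishly and can transfer the wrong ligand, and the facial problem at C6 is the same as in the chosen route. More important, A1 ends in a terminal alkene at C1 and says nothing about the ring. Closing C1=C10 from it would mean a metathesis that must form a cis trisubstituted alkene in a ten-membered ring, or an oxidative cleavage that cannot distinguish the terminal alkene from the more electron-rich C4=C5 alkene. On structure the two plans share the lactone, the C6–C8 triad and the Z alkene. On mechanism they share the syn carbocupration. On step economy Alternative 1 is one step shorter up to the lactone but longer overall, because the chosen route carries C10 as a masked alkyne from the first step.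

Alternative 2: The cut is C2–C3 of the ten-membered ring, paid for by a C5–C10 bond in a six-membered precursor. The forward step is the anionic oxy-Cope rearrangement (KH, 18-crown-6) of the cis-1-vinyl-2-isopropenylcyclohexanol A3 to the ten-membered C10 ketone A4. In its favour: the medium ring arises by ring expansion, with no dilution and no entropic penalty, and C6 to C9 are set beforehand on a cyclohexane where stereocontrol is routine. On ring formation it is the better of the two plans. Against it: the cis C4=C5 alkene requires the cis-divinyl arrangement and a boat-like transition state, whereas the easier chair pathway leads to the trans alkene. The C10 ketone must then be turned regioselectively into the C1=C10 alkene bearing C14, with enolisation towards C1 and not towards the oxygenated C9. O8 and O9 leave the key step under one acetonide although the target needs them differentiated. The lactone is still two oxidation-state changes away. On mechanism the sigmatropic shift is more predictable in connectivity but less so in alkene geometry, while the chosen ring closure has no geometry at stake. On step economy A3 needs six contiguous stereocentres, two of which are destroyed, and the end game is longer, so the total is expected to be higher.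

Alternative 3: The cut, read backwards, is the formation of a C4–C9 bond that turns the ten-membered ring into a cis-decalin. The forward step is the Grob fragmentation (KOtBu) of the hydroxy mesylate A5 to the enone lactone A6. In its favour: both alkene geometries are fixed by the substrate, C1=C10 because it sits in a cyclohexene and C4=C5 by the anti-periplanar relation of the C4–C9 bond and the C5 leaving group. The lactone and C14 are already in place, and no dilution is needed. On alkene geometry and on the number of steps after the key step it is the better plan. Against it: A6 has its C8 stereocentre α to the new ketone and a lactone in the presence of alkoxide base, so epimerisation and acyl transfer threaten at the moment of fragmentation. The C9 ketone must still be reduced to the 9R carbinol in a flexible ring, which is no more certain than the facial selectivity of the chosen ring closure (equal on this point). A5 is a cis-decalin with a quaternary C4, a tertiary C9 carbinol and six stereocentres, three of which are sacrificed. On step economy the short end game is outweighed by the long way to A5.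

Key step: step 10

Remark on the chemistry (assumption): the nitronate addition of step 3 is taken to follow the syn course (C6 and O8 on the same side of the extended C12–C9 chain) that nitronates show with dioxolanyl-substituted enoates.
Check of structures: 19 and 21 as drawn agree with the target at C6, C7, C8 and C9 and at the C4=C5 alkene, so no structure had to be corrected. The design changes concern how 19 is reached and the omission of any free hydroxyl at the stage of the iodination.

## Route

Step 1
Reactants: 1 (4-bromobut-1-yn-1-yl)trimethylsilane; 2 propyne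
Product: 6 (Z)-1-iodo-2-methyl-6-(trimethylsilyl)hex-1-en-5-yne, via Grignard reagent 3 (not isolated), via alkylcopper 4 (not isolated), via alkenylcopper 5 (not isolated)
Conditions: Mg, Et2O, rt; CuBr·SMe2, Et2O/Me2S, −45 °C; 2 (excess), −25 °C; I2, THF, −45 → 0 °C
Reagents that add atoms: iodine, [I][I]
Why: Grignard formation, transmetalation to monovalent copper and syn carbocupration of propyne (alkyl to C4, copper to C5) put the chain cis to the metal; iodinolysis goes with retention, so the iodide is Z. The silyl cap keeps the chain alkyne out of the reaction.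

Step 2
Reactants: 7 (R)-2,3-O-isopropylideneglyceraldehyde
Product: 8 methyl (2Z)-3-[(4S)-2,2-dimethyl-1,3-dioxolan-4-yl]prop-2-enoate
Conditions: Ph3P=CHCO2Me, MeOH, 0 °C
Reagents that add atoms: methyl (triphenylphosphoranylidene)acetate, COC(=O)C=P(c1ccccc1)(c1ccccc1)c1ccccc1
Why: Wittig olefination with a stabilised ylide; in methanol α-alkoxy aldehydes of this type should favour the Z-enoate, and the minor E isomer is removed by chromatography. C8 is not touched (its descriptor changes only by the priority rules).

Step 3
Reactants: 8 methyl (2Z)-3-[(4S)-2,2-dimethyl-1,3-dioxolan-4-yl]prop-2-enoate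
Product: 9 methyl (3S)-3-[(4S)-2,2-dimethyl-1,3-dioxolan-4-yl]-4-nitrobutanoate
Conditions: MeNO2 (10 equiv), DBU, MeCN, 0 °C → rt
Reagents that add atoms: nitromethane, C[N+](=O)[O-]
Why: Michael addition of a nitronate as formyl anion equivalent creates C7. Allylic 1,3-strain holds the C8–H bond in the enoate plane and the nitronate should add anti to the C8–C9 bond, past the smaller ring oxygen, which gives the syn adduct (C6 and O8 syn).

Step 4
Reactants: 9 methyl (3S)-3-[(4S)-2,2-dimethyl-1,3-dioxolan-4-yl]-4-nitrobutanoate
Product: 11 methyl (3R)-3-[(4S)-2,2-dimethyl-1,3-dioxolan-4-yl]-4-oxobutanoate, via sodium nitronate 10 (not isolated)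
Conditions: NaOMe (1.05 equiv), MeOH, 0 °C; O3, MeOH/CH2Cl2, −78 °C; N2 purge; pH 7 buffer
Reagents that add atoms: ozone, [O-][O+]=O
Why: Nef reaction in its ozonolytic form: the C=N bond of the nitronate is cleaved at −78 °C, which frees the aldehyde without acid (acetonide) and without lasting base (epimerisable C7, β-alkoxy group). The crude aldehyde is used at once.

Step 5
Reactants: 6 (Z)-1-iodo-2-methyl-6-(trimethylsilyl)hex-1-en-5-yne; 11 methyl (3R)-3-[(4S)-2,2-dimethyl-1,3-dioxolan-4-yl]-4-oxobutanoate
Product: 14 (4S,5R)-4-[(4S)-2,2-dimethyl-1,3-dioxolan-4-yl]-5-[(1Z)-2-methyl-6-(trimethylsilyl)hex-1-en-5-yn-1-yl]oxolan-2-one, via alkenyllithium 12 (not isolated), via lithium alkoxide 13 (not isolated)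
Conditions: 6, tBuLi (2.0 equiv), Et2O, −78 °C; then 11, −78 → 0 °C; aq. NH4Cl
Reagents that add atoms: none
Why: Iodine–lithium exchange with retention, 1,2-addition to the aldehyde (faster than to the ester) and lactonisation of the γ-alkoxide by acyl substitution. C6 is set by Felkin–Anh 1,2-induction from C7 (dioxolanyl as the large group) reinforced by 1,3-anti induction from O8 (the matched case of an anti aldehyde), which should give the 6,7-trans lactone.

Step 6
Reactants: 14 (4S,5R)-4-[(4S)-2,2-dimethyl-1,3-dioxolan-4-yl]-5-[(1Z)-2-methyl-6-(trimethylsilyl)hex-1-en-5-yn-1-yl]oxolan-2-one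
Product: 15 (4S,5R)-4-[(4S)-2,2-dimethyl-1,3-dioxolan-4-yl]-5-[(1Z)-6-iodo-2-methylhex-1-en-5-yn-1-yl]oxolan-2-one
Conditions: N-iodosuccinimide (1.2 equiv), AgNO3 (10 mol%), DMF, rt, dark
Reagents that add atoms: N-iodosuccinimide, O=C1CCC(=O)N1I
Why: Silver-catalysed desilylative iodination: the silylalkyne becomes a silver acetylide that is iodinated at carbon. The neutral conditions spare lactone, acetonide and alkene, and no free hydroxyl is present that could add to an iodonium ion.

Step 7
Reactants: 15 (4S,5R)-4-[(4S)-2,2-dimethyl-1,3-dioxolan-4-yl]-5-[(1Z)-6-iodo-2-methylhex-1-en-5-yn-1-yl]oxolan-2-one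
Product: 16 (4R,5R)-4-[(1S)-1,2-dihydroxyethyl]-5-[(1Z)-6-iodo-2-methylhex-1-en-5-yn-1-yl]oxolan-2-one
Conditions: AcOH/H2O 4:1, 35 °C
Reagents that add atoms: none
Why: Acid-catalysed acetal hydrolysis. The trans lactone on O6 should be favoured over the cis γ-lactone on O8 and the δ-lactone on O9, and mild acid with short contact keeps the acyl group where it is.

Step 8
Reactants: 16 (4R,5R)-4-[(1S)-1,2-dihydroxyethyl]-5-[(1Z)-6-iodo-2-methylhex-1-en-5-yn-1-yl]oxolan-2-one
Product: 18 (4S,5R)-4-[(1S)-1-(tert-butyldimethylsilyloxy)-2-(triethylsilyloxy)ethyl]-5-[(1Z)-6-iodo-2-methylhex-1-en-5-yn-1-yl]oxolan-2-one, via mono-TES ether 17 (not isolated)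
Conditions: TESCl (1.05 equiv), imidazole, CH2Cl2, −40 °C; then 2,6-lutidine, TBSOTf, −40 → 0 °C
Reagents that add atoms: chlorotriethylsilane, CC[Si](Cl)(CC)CC; tert-butyldimethylsilyl trifluoromethanesulfonate, CC(C)(C)[Si](C)(C)OS(=O)(=O)C(F)(F)F
Why: Sequential silylation in one flask: the primary C9 hydroxyl takes the labile TES group at low temperature, then the silyl triflate caps the hindered C8 hydroxyl as the robust, non-chelating TBS ether that is carried to the last step.

Step 9
Reactants: 18 (4S,5R)-4-[(1S)-1-(tert-butyldimethylsilyloxy)-2-(triethylsilyloxy)ethyl]-5-[(1Z)-6-iodo-2-methylhex-1-en-5-yn-1-yl]oxolan-2-one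
Product: 19 (2S)-2-(tert-butyldimethylsilyloxy)-2-[(2R,3S)-2-[(1Z)-6-iodo-2-methylhex-1-en-5-yn-1-yl]-5-oxooxolan-3-yl]acetaldehyde
Conditions: (COCl)2, DMSO, CH2Cl2, −78 → −40 °C; Et3N, −78 → −20 °C
Reagents that add atoms: none
Why: Swern oxidation applied to a primary TES ether: the activated sulfoxide attacks the ether oxygen, the chlorosilane leaves and the alkoxysulfonium ylide collapses to the aldehyde, while the secondary TBS ether is inert. The α-silyloxy aldehyde is made cold and used directly.

Step 10
Reactants: 19 (2S)-2-(tert-butyldimethylsilyloxy)-2-[(2R,3S)-2-[(1Z)-6-iodo-2-methylhex-1-en-5-yn-1-yl]-5-oxooxolan-3-yl]acetaldehyde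
Product: 21 (6R,7S,8S,9R)-8-(tert-butyldimethylsilyloxy)-9-hydroxy-13,14-dinorgermacr-4Z-en-1(10)-yn-12,6-olide, via alkynylchromium 20 (not isolated)
Conditions: CrCl2 (6 equiv), NiCl2 (1 mol%), degassed THF, 0.002 M, slow addition of 19 over 12 h, rt; aq. NH4Cl
Reagents that add atoms: none
Why: Two equivalents of divalent chromium (nickel assisting the oxidative addition) reduce the C10–I bond to the alkynyl species 20 of trivalent chromium, which adds to the C9 formyl group to give a chromium alkoxide that is hydrolysed on work-up. The closest known reaction type is the intramolecular Nozaki–Hiyama–Kishi haloalkyne–aldehyde cyclisation used to close nine- and ten-membered cycloalkynes. The ten-membered ring closes in a 10-exo-trig mode, the carbonyl oxygen staying outside the ring. The new C9 centre is controlled by C8: in the Felkin–Anh arrangement the C8–OSi bond lies anti to the incoming alkynyl carbon, which places C7 gauche to C10 as the ring requires and leads to the 8,9-anti (9R) carbinol; the bulky TBS ether shuts off the chelate pathway. Chemoselectivity for the aldehyde over the lactone rests on the low basicity and carbonyl selectivity of organochromium reagents. Ring closure over oligomerisation rests on slow addition at high dilution, on the turn imposed by the trans lactone and the cis C4=C5 alkene, and on the fact that a ten-membered ring holds the C2–C1≡C10–C9 unit with only modest bending. No alkene geometry is at stake in this step.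

Step 11
Reactants: 21 (6R,7S,8S,9R)-8-(tert-butyldimethylsilyloxy)-9-hydroxy-13,14-dinorgermacr-4Z-en-1(10)-yn-12,6-olide
Product: 22 8-(tert-butyldimethylsilyloxy)-9-hydroxy-10-(tributylstannyl)-13,14-dinorgermacra-1(10),4-dien-12,6-olide (both ring alkenes cis; H on C1 and tin on C10 on the same side; C6 to C9 as in 21)
Conditions: Bu3SnH (1.3 equiv, slow addition), Pd(PPh3)4 (5 mol%), THF, 0 °C → rt
Reagents that add atoms: tributyltin hydride, CCCC[SnH](CCCC)CCCC
Why: Palladium-catalysed hydrostannation: zerovalent palladium inserts into Sn–H and delivers H and Sn to the same face of the alkyne, so within the ring only the cis alkene can form. The free propargylic hydroxyl steers tin to the proximal carbon C10 and hydrogen to C1.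

Step 12
Reactants: 22 8-(tert-butyldimethylsilyloxy)-9-hydroxy-10-(tributylstannyl)-13,14-dinorgermacra-1(10),4-dien-12,6-olide
Product: 23 8-(tert-butyldimethylsilyloxy)-9-hydroxy-10-iodo-13,14-dinorgermacra-1(10),4-dien-12,6-olide (both ring alkenes cis; C6 to C9 as in 21)
Conditions: I2 (1.05 equiv), CH2Cl2, −78 → 0 °C
Reagents that add atoms: iodine, [I][I]
Why: Iododestannylation, an ipso substitution at the C–Sn bond with retention of geometry. At low temperature the C–Sn bond should react far faster than the trisubstituted alkene, which limits transannular iodoetherification.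

Step 13
Reactants: 23 8-(tert-butyldimethylsilyloxy)-9-hydroxy-10-iodo-13,14-dinorgermacra-1(10),4-dien-12,6-olide
Product: 24 8-(tert-butyldimethylsilyloxy)-9,14-dihydroxy-13-norgermacra-1(10)Z,4Z-dien-12,6-olide (C6 to C9 as in 21)
Conditions: Bu3SnCH2OH (1.5 equiv), Pd(PPh3)4 (10 mol%), 1,4-dioxane, 85 °C
Reagents that add atoms: (tributylstannyl)methanol, OC[Sn](CCCC)(CCCC)CCCC
Why: Stille coupling transfers the hydroxymethyl group to C10 with retention and completes the cis trisubstituted alkene with C14 trans to C2. The temperature stays well below that at which a cis,cis-cyclodeca-1,5-diene would be expected to undergo Cope rearrangement.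

Step 14
Reactants: 24 8-(tert-butyldimethylsilyloxy)-9,14-dihydroxy-13-norgermacra-1(10)Z,4Z-dien-12,6-olide
Product: 25 8-(tert-butyldimethylsilyloxy)-9,14-bis(triethylsilyloxy)-13-norgermacra-1(10)Z,4Z-dien-12,6-olide
Conditions: TESOTf (2.5 equiv), 2,6-lutidine, CH2Cl2, −78 → 0 °C
Reagents that add atoms: triethylsilyl trifluoromethanesulfonate, CC[Si](CC)(CC)OS(=O)(=O)C(F)(F)F
Why: Silylation of both allylic hydroxyls so that the lactone can be enolised cleanly. TES is chosen because it can later be removed beside the secondary TBS ether on O8.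

Step 15
Reactants: 25 8-(tert-butyldimethylsilyloxy)-9,14-bis(triethylsilyloxy)-13-norgermacra-1(10)Z,4Z-dien-12,6-olide
Product: 29 8-(tert-butyldimethylsilyloxy)-9,14-bis(triethylsilyloxy)germacra-1(10)Z,4Z,11(13)-trien-12,6-olide, via lithium enolate 26 (not isolated), via Mannich base 27 (not isolated), via ammonium iodide 28 (not isolated)
Conditions: LiN(iPr)2, THF, −78 °C; CH2=NMe2+ I−, −78 → 0 °C; then MeI, MeOH/THF, rt; then aq. NaHCO3, CH2Cl2, rt
Reagents that add atoms: Eschenmoser's salt (N,N-dimethylmethyleneiminium iodide), C=[N+](C)C.[I-]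
Why: Mannich reaction of the lactone enolate with Eschenmoser's salt, quaternisation and mild base elimination install the exocyclic C11=C13 alkene. C7 is not enolisable, and the step comes after all tin and palladium chemistry because the product is a Michael acceptor.

Step 16
Reactants: 29 8-(tert-butyldimethylsilyloxy)-9,14-bis(triethylsilyloxy)germacra-1(10)Z,4Z,11(13)-trien-12,6-olide
Product: 30 8-(tert-butyldimethylsilyloxy)-9,14-dihydroxygermacra-1(10)Z,4Z,11(13)-trien-12,6-olide
Conditions: PPTS (cat.), MeOH/CH2Cl2, 0 °C → rt
Reagents that add atoms: none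
Why: Mild acid methanolysis removes both triethylsilyl ethers and leaves the hindered secondary TBS ether; no base is present that could trigger oxa-Michael addition to the methylene lactone.

Step 17
Reactants: 30 8-(tert-butyldimethylsilyloxy)-9,14-dihydroxygermacra-1(10)Z,4Z,11(13)-trien-12,6-olide; 31 (R)-2-methylbutanoic acid
Product: 32 8-(tert-butyldimethylsilyloxy)-9-hydroxy-14-[(2R)-2-methylbutanoyloxy]germacra-1(10)Z,4Z,11(13)-trien-12,6-olide
Conditions: 31 (1.1 equiv), DCC, DMAP (10 mol%), CH2Cl2, −20 → 0 °C
Reagents that add atoms: none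
Why: Steglich esterification: the primary allylic C14 hydroxyl should react far faster than the secondary C9 hydroxyl flanked by the silyl ether. Low temperature and little DMAP protect the α-centre of the acid.

Step 18
Reactants: 32 8-(tert-butyldimethylsilyloxy)-9-hydroxy-14-[(2R)-2-methylbutanoyloxy]germacra-1(10)Z,4Z,11(13)-trien-12,6-olide
Product: 33 9-acetoxy-8-(tert-butyldimethylsilyloxy)-14-[(2R)-2-methylbutanoyloxy]germacra-1(10)Z,4Z,11(13)-trien-12,6-olide
Conditions: Ac2O, pyridine, DMAP (cat.), CH2Cl2, 0 °C → rt
Reagents that add atoms: acetic anhydride, CC(=O)OC(C)=O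
Why: DMAP-catalysed acetylation of the only free hydroxyl; O8 is still silylated, so no regiochemical question arises.

Step 19
Reactants: 33 9-acetoxy-8-(tert-butyldimethylsilyloxy)-14-[(2R)-2-methylbutanoyloxy]germacra-1(10)Z,4Z,11(13)-trien-12,6-olide
Product: 34 (6R,7R,8S,9R)-9-acetoxy-8-hydroxy-14-[(2R)-2-methylbutanoyloxy]germacra-1(10)Z,4Z,11(13)-trien-12,6-olide (target)
Conditions: HF·pyridine, THF, 0 °C → rt
Reagents that add atoms: none
Why: Acidic fluoride cleaves the Si–O bond without ever generating an alkoxide, which should avoid acetyl shift from O9 to O8, relactonisation onto O8 and oxa-Michael addition.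

## Compound list

1 | (4-bromobut-1-yn-1-yl)trimethylsilane | C[Si](C)(C)C#CCCBr | starting material
2 | propyne | CC#C | starting material
3 | [4-(trimethylsilyl)but-3-yn-1-yl]magnesium bromide (not isolated) | C[Si](C)(C)C#CCC[Mg]Br | intermediate
4 | [4-(trimethylsilyl)but-3-yn-1-yl]copper (not isolated) | C[Si](C)(C)C#CCC[Cu] | intermediate
5 | [(1Z)-2-methyl-6-(trimethylsilyl)hex-1-en-5-yn-1-yl]copper (not isolated) | C[Si](C)(C)C#CCC/C(C)=C\[Cu] | intermediate
6 | (Z)-1-iodo-2-methyl-6-(trimethylsilyl)hex-1-en-5-yne | C[Si](C)(C)C#CCC/C(C)=C\I | intermediate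
7 | (R)-2,3-O-isopropylideneglyceraldehyde | O=C[C@H]1COC(C)(C)O1 | starting material
8 | methyl (2Z)-3-[(4S)-2,2-dimethyl-1,3-dioxolan-4-yl]prop-2-enoate | COC(=O)/C=C\[C@H]1COC(C)(C)O1 | intermediate
9 | methyl (3S)-3-[(4S)-2,2-dimethyl-1,3-dioxolan-4-yl]-4-nitrobutanoate | COC(=O)C[C@@H](C[N+](=O)[O-])[C@H]1COC(C)(C)O1 | intermediate
10 | sodium nitronate of 9 (not isolated) | COC(=O)C[C@@H](C=[N+]([O-])[O-])[C@H]1COC(C)(C)O1.[Na+] | intermediate
11 | methyl (3R)-3-[(4S)-2,2-dimethyl-1,3-dioxolan-4-yl]-4-oxobutanoate | COC(=O)C[C@@H](C=O)[C@H]1COC(C)(C)O1 | intermediate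
12 | [(1Z)-2-methyl-6-(trimethylsilyl)hex-1-en-5-yn-1-yl]lithium (not isolated) | C[Si](C)(C)C#CCC/C(C)=C\[Li] | intermediate
13 | lithium alkoxide of methyl (3S,4R,5Z)-3-[(4S)-2,2-dimethyl-1,3-dioxolan-4-yl]-4-hydroxy-6-methyl-10-(trimethylsilyl)dec-5-en-9-ynoate (not isolated) | COC(=O)C[C@@H]([C@H](O[Li])/C=C(/C)CCC#C[Si](C)(C)C)[C@H]1COC(C)(C)O1 | intermediate
14 | (4S,5R)-4-[(4S)-2,2-dimethyl-1,3-dioxolan-4-yl]-5-[(1Z)-2-methyl-6-(trimethylsilyl)hex-1-en-5-yn-1-yl]oxolan-2-one | O=C1C[C@H]([C@H]2COC(C)(C)O2)[C@@H](/C=C(/C)CCC#C[Si](C)(C)C)O1 | intermediate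
15 | (4S,5R)-4-[(4S)-2,2-dimethyl-1,3-dioxolan-4-yl]-5-[(1Z)-6-iodo-2-methylhex-1-en-5-yn-1-yl]oxolan-2-one | O=C1C[C@H]([C@H]2COC(C)(C)O2)[C@@H](/C=C(/C)CCC#CI)O1 | intermediate
16 | (4R,5R)-4-[(1S)-1,2-dihydroxyethyl]-5-[(1Z)-6-iodo-2-methylhex-1-en-5-yn-1-yl]oxolan-2-one | O=C1C[C@H]([C@H](O)CO)[C@@H](/C=C(/C)CCC#CI)O1 | intermediate
17 | (4R,5R)-4-[(1S)-1-hydroxy-2-(triethylsilyloxy)ethyl]-5-[(1Z)-6-iodo-2-methylhex-1-en-5-yn-1-yl]oxolan-2-one (not isolated) | O=C1C[C@H]([C@H](O)CO[Si](CC)(CC)CC)[C@@H](/C=C(/C)CCC#CI)O1 | intermediate
18 | (4S,5R)-4-[(1S)-1-(tert-butyldimethylsilyloxy)-2-(triethylsilyloxy)ethyl]-5-[(1Z)-6-iodo-2-methylhex-1-en-5-yn-1-yl]oxolan-2-one | O=C1C[C@H]([C@H](O[Si](C)(C)C(C)(C)C)CO[Si](CC)(CC)CC)[C@@H](/C=C(/C)CCC#CI)O1 | intermediate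
19 | (2S)-2-(tert-butyldimethylsilyloxy)-2-[(2R,3S)-2-[(1Z)-6-iodo-2-methylhex-1-en-5-yn-1-yl]-5-oxooxolan-3-yl]acetaldehyde | O=C1C[C@H]([C@H](O[Si](C)(C)C(C)(C)C)C=O)[C@@H](/C=C(/C)CCC#CI)O1 | intermediate
20 | alkynylchromium dichloride from 19, trivalent chromium on C10 (not isolated) | O=C1C[C@H]([C@H](O[Si](C)(C)C(C)(C)C)C=O)[C@@H](/C=C(/C)CCC#C[Cr](Cl)Cl)O1 | intermediate
21 | (6R,7S,8S,9R)-8-(tert-butyldimethylsilyloxy)-9-hydroxy-13,14-dinorgermacr-4Z-en-1(10)-yn-12,6-olide | C1C(=O)O[C@@H]2/C=C(/C)CCC#C[C@@H](O)[C@@H](O[Si](C)(C)C(C)(C)C)[C@@H]12 | intermediate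
22 | 8-(tert-butyldimethylsilyloxy)-9-hydroxy-10-(tributylstannyl)-13,14-dinorgermacra-1(10),4-dien-12,6-olide, both ring alkenes cis | C1C(=O)O[C@@H]2/C=C(/C)CC/C=C(/[Sn](CCCC)(CCCC)CCCC)[C@@H](O)[C@@H](O[Si](C)(C)C(C)(C)C)[C@@H]12 | intermediate
23 | 8-(tert-butyldimethylsilyloxy)-9-hydroxy-10-iodo-13,14-dinorgermacra-1(10),4-dien-12,6-olide, both ring alkenes cis | C1C(=O)O[C@@H]2/C=C(/C)CC/C=C(/I)[C@@H](O)[C@@H](O[Si](C)(C)C(C)(C)C)[C@@H]12 | intermediate
24 | 8-(tert-butyldimethylsilyloxy)-9,14-dihydroxy-13-norgermacra-1(10)Z,4Z-dien-12,6-olide | C1C(=O)O[C@@H]2/C=C(/C)CC/C=C(/CO)[C@@H](O)[C@@H](O[Si](C)(C)C(C)(C)C)[C@@H]12 | intermediate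
25 | 8-(tert-butyldimethylsilyloxy)-9,14-bis(triethylsilyloxy)-13-norgermacra-1(10)Z,4Z-dien-12,6-olide | C1C(=O)O[C@@H]2/C=C(/C)CC/C=C(/CO[Si](CC)(CC)CC)[C@@H](O[Si](CC)(CC)CC)[C@@H](O[Si](C)(C)C(C)(C)C)[C@@H]12 | intermediate
26 | lithium enolate of 25 (not isolated) | C1=C(O[Li])O[C@@H]2/C=C(/C)CC/C=C(/CO[Si](CC)(CC)CC)[C@@H](O[Si](CC)(CC)CC)[C@@H](O[Si](C)(C)C(C)(C)C)[C@@H]12 | intermediate
27 | 11-(dimethylaminomethyl) derivative of 25, C11 epimers (not isolated) | CN(C)CC1C(=O)O[C@@H]2/C=C(/C)CC/C=C(/CO[Si](CC)(CC)CC)[C@@H](O[Si](CC)(CC)CC)[C@@H](O[Si](C)(C)C(C)(C)C)[C@@H]12 | intermediate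
28 | trimethylammonium iodide of 27 (not isolated) | C[N+](C)(C)CC1C(=O)O[C@@H]2/C=C(/C)CC/C=C(/CO[Si](CC)(CC)CC)[C@@H](O[Si](CC)(CC)CC)[C@@H](O[Si](C)(C)C(C)(C)C)[C@@H]12.[I-] | intermediate
29 | 8-(tert-butyldimethylsilyloxy)-9,14-bis(triethylsilyloxy)germacra-1(10)Z,4Z,11(13)-trien-12,6-olide | C=C1C(=O)O[C@@H]2/C=C(/C)CC/C=C(/CO[Si](CC)(CC)CC)[C@@H](O[Si](CC)(CC)CC)[C@@H](O[Si](C)(C)C(C)(C)C)[C@@H]12 | intermediate
30 | 8-(tert-butyldimethylsilyloxy)-9,14-dihydroxygermacra-1(10)Z,4Z,11(13)-trien-12,6-olide | C=C1C(=O)O[C@@H]2/C=C(/C)CC/C=C(/CO)[C@@H](O)[C@@H](O[Si](C)(C)C(C)(C)C)[C@@H]12 | intermediate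
31 | (R)-2-methylbutanoic acid | CC[C@@H](C)C(=O)O | starting material
32 | 8-(tert-butyldimethylsilyloxy)-9-hydroxy-14-[(2R)-2-methylbutanoyloxy]germacra-1(10)Z,4Z,11(13)-trien-12,6-olide | C=C1C(=O)O[C@@H]2/C=C(/C)CC/C=C(/COC(=O)[C@H](C)CC)[C@@H](O)[C@@H](O[Si](C)(C)C(C)(C)C)[C@@H]12 | intermediate
33 | 9-acetoxy-8-(tert-butyldimethylsilyloxy)-14-[(2R)-2-methylbutanoyloxy]germacra-1(10)Z,4Z,11(13)-trien-12,6-olide | C=C1C(=O)O[C@@H]2/C=C(/C)CC/C=C(/COC(=O)[C@H](C)CC)[C@@H](OC(C)=O)[C@@H](O[Si](C)(C)C(C)(C)C)[C@@H]12 | intermediate
34 | (6R,7R,8S,9R)-9-acetoxy-8-hydroxy-14-[(2R)-2-methylbutanoyloxy]germacra-1(10)Z,4Z,11(13)-trien-12,6-olide | C=C1C(=O)O[C@@H]2/C=C(/C)CC/C=C(/COC(=O)[C@H](C)CC)[C@@H](OC(C)=O)[C@@H](O)[C@@H]12 | target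

## Step count and least certain steps

Total: 19 steps. Longest linear sequence: 18 steps (7 to 34, steps 2 to 19); step 1 supplies the side branch 6.

Step 10 (key step). Most likely to go wrong: attack on the wrong face of the aldehyde, because strain in the cyclic transition state can override the Felkin–Anh preference, together with intermolecular coupling, because the chain from C1 to C7 is flexible. Protonation of the alkynylchromium to the terminal alkyne is a further loss. Fallback: it sets out from 19 and accepts whatever facial ratio the cyclisation gives. The unwanted carbinol, the 9-epimeric cycloalkynol F1, alone or mixed with 21, is oxidised (Dess–Martin periodinane, NaHCO3, CH2Cl2) to the ring ynone F2. The C9 configuration is then set by reagent control in an asymmetric transfer hydrogenation with RuCl[(S,S)-TsDPEN](p-cymene) in propan-2-ol, the antipode expected to place the hydroxyl as in 21 with the alkyne as the directing π-group. The route is rejoined at 21. The stereocentre is thus made by C=O reduction and no longer by the C–C bond formation.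

Step 3. Most likely to go wrong: poor facial selectivity of the nitronate addition, since the sense rests on a conformational preference of the dioxolanyl enoate and not on a rigid template, and partial retro-addition under base. Fallback: it sets out from 8 and makes the C7–C11 bond by a sigmatropic shift. Reduction with iBu2AlH (CH2Cl2, −78 °C) gives the allylic alcohol (2Z)-3-[(4S)-2,2-dimethyl-1,3-dioxolan-4-yl]prop-2-en-1-ol F3. Johnson–Claisen rearrangement with trimethyl orthoacetate and catalytic propionic acid at about 130 °C gives the pentenoate methyl (3S)-3-[(4S)-2,2-dimethyl-1,3-dioxolan-4-yl]pent-4-enoate F4; with the C8–H bond eclipsing the Z alkene, the new bond should form anti to the C8–O bond, which corresponds to the same C7 configuration. Ozonolysis (O3, CH2Cl2, −78 °C; PPh3) of the vinyl group rejoins the route at 11. This path also avoids the Nef reaction of step 4.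

Step 5. Most likely to go wrong: incomplete facial selectivity at C6, and enolisation of the α-branched, β-alkoxy aldehyde by the basic organolithium with loss of the C7 configuration. Fallback: it sets out from 6 and 11 as in step 5 and recycles the wrong isomer by inversion. The cis-lactone (4S,5S)-4-[(4S)-2,2-dimethyl-1,3-dioxolan-4-yl]-5-[(1Z)-2-methyl-6-(trimethylsilyl)hex-1-en-5-yn-1-yl]oxolan-2-one F5 is separated and opened with LiOH (THF/H2O, 0 °C). The resulting hydroxy acid (3S,4S,5Z)-3-[(4S)-2,2-dimethyl-1,3-dioxolan-4-yl]-4-hydroxy-6-methyl-10-(trimethylsilyl)dec-5-en-9-ynoic acid F6 is closed under Mitsunobu conditions (PPh3, diisopropyl azodicarboxylate, THF, 0 °C), in which the carboxylate displaces the activated C6 oxygen with inversion. The route is rejoined at 14. Loss of the alkyne silyl group in the saponification would be harmless, because the conditions of step 6 iodinate a terminal alkyne as well and the route would then be rejoined at 15.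

Step 11. Most likely to go wrong: delivery of tin to C1 and not to C10, because C10 is crowded by the C9 carbinol and the C8 silyl ether, and reduction of excess tin hydride to the distannane before it adds. Fallback: it sets out from 21 and fixes the regiochemistry by a tether. Silylation of O9 with (bromomethyl)chlorodimethylsilane and imidazole gives the (bromomethyl)dimethylsilyl ether F7. Bu3SnH with AIBN in benzene at 80 °C generates the α-silyl radical, which closes 5-exo-dig onto C10 and so forms the C10–C14 bond. The vinyl radical at C1 takes hydrogen to give the cyclic siloxane F8, in which the ring constraint allows only the cis ring alkene. Tamao–Fleming oxidation (H2O2, KF, KHCO3, THF/MeOH) turns C14–Si into C14–OH and frees O9. The route is rejoined at 24, so steps 11 to 13 are replaced as a block.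

## Further compounds

F1 | step 10 | (6R,7S,8S,9S)-8-(tert-butyldimethylsilyloxy)-9-hydroxy-13,14-dinorgermacr-4Z-en-1(10)-yn-12,6-olide (9-epimer of 21) | C1C(=O)O[C@@H]2/C=C(/C)CCC#C[C@H](O)[C@@H](O[Si](C)(C)C(C)(C)C)[C@@H]12
F2 | step 10 | 8-(tert-butyldimethylsilyloxy)-9-oxo-13,14-dinorgermacr-4Z-en-1(10)-yn-12,6-olide | C1C(=O)O[C@@H]2/C=C(/C)CCC#CC(=O)[C@@H](O[Si](C)(C)C(C)(C)C)[C@@H]12
F3 | step 3 | (2Z)-3-[(4S)-2,2-dimethyl-1,3-dioxolan-4-yl]prop-2-en-1-ol | OC/C=C\[C@H]1COC(C)(C)O1
F4 | step 3 | methyl (3S)-3-[(4S)-2,2-dimethyl-1,3-dioxolan-4-yl]pent-4-enoate | COC(=O)C[C@@H](C=C)[C@H]1COC(C)(C)O1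
F5 | step 5 | (4S,5S)-4-[(4S)-2,2-dimethyl-1,3-dioxolan-4-yl]-5-[(1Z)-2-methyl-6-(trimethylsilyl)hex-1-en-5-yn-1-yl]oxolan-2-one | O=C1C[C@H]([C@H]2COC(C)(C)O2)[C@H](/C=C(/C)CCC#C[Si](C)(C)C)O1
F6 | step 5 | (3S,4S,5Z)-3-[(4S)-2,2-dimethyl-1,3-dioxolan-4-yl]-4-hydroxy-6-methyl-10-(trimethylsilyl)dec-5-en-9-ynoic acid | OC(=O)C[C@@H]([C@@H](O)/C=C(/C)CCC#C[Si](C)(C)C)[C@H]1COC(C)(C)O1
F7 | step 11 | 9-O-[(bromomethyl)dimethylsilyl] ether of 21 | C1C(=O)O[C@@H]2/C=C(/C)CCC#C[C@@H](O[Si](C)(C)CBr)[C@@H](O[Si](C)(C)C(C)(C)C)[C@@H]12
F8 | step 11 | cyclic siloxane bridging O9 and C14 (1,2-oxasilolane fused at C9–C10, both ring alkenes cis) | C1C(=O)O[C@@H]2/C=C(/C)CC/C=C3/C[Si](C)(C)O[C@H]3[C@@H](O[Si](C)(C)C(C)(C)C)[C@@H]12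
A1 | alternative 1 | (4S,5R)-4-[(4S)-2,2-dimethyl-1,3-dioxolan-4-yl]-5-[(1Z)-2-methylhexa-1,5-dien-1-yl]oxolan-2-one | C1C(=O)O[C@H](/C=C(/C)CCC=C)[C@H]1[C@H]2COC(C)(C)O2
A2 | alternative 1 | but-3-enylmagnesium bromide | C=CCC[Mg]Br
A3 | alternative 2 | cis-1-vinyl-2-isopropenylcyclohexanol carrying the C6 p-methoxybenzyl ether, the C7 side chain and the C8–C9 acetonide | C=C[C@]1(O)[C@H](C(C)=C)[C@@H](OCc2ccc(OC)cc2)[C@H](C(=C)COCc2ccc(OC)cc2)[C@@H]3OC(C)(C)O[C@H]13
A4 | alternative 2 | ten-membered C10 ketone with the cis C4=C5 alkene | O=C1CCC/C(C)=C\[C@@H](OCc2ccc(OC)cc2)[C@H](C(=C)COCc2ccc(OC)cc2)[C@@H]3OC(C)(C)O[C@H]13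
A5 | alternative 3 | cis-fused decalin hydroxy mesylate (C9 tertiary alcohol, C5 mesylate, lactone on C6–C7) | C1C(=O)O[C@@H]2[C@@H](OS(C)(=O)=O)[C@@]3(C)CCC=C(CO[Si](C)(C)C(C)(C)C)[C@@]3(O)[C@@H](OCc4ccc(OC)cc4)[C@@H]12
A6 | alternative 3 | ten-membered enone lactone (C9 ketone, both ring alkenes cis) | C1C(=O)O[C@@H]2/C=C(/C)CC/C=C(/CO[Si](C)(C)C(C)(C)C)C(=O)[C@@H](OCc3ccc(OC)cc3)[C@@H]12
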